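**Retrosynthetic overview**
1. The oxepine ring is formed last: target ⇐ artocarpin, by enantioselective epoxidation of the 3-prenyl group and in-flask 7-exo opening of the (R)-epoxide by the 2'-phenoxide (inversion gives S).
2. Artocarpin ⇐ 6-iodo-3-prenylflavone triol + (E)-3-methylbut-1-enyl boronate (Suzuki), so the acid-sensitive styrenyl chain enters after all acid chemistry.
3. Ring C ⇐ 2-prenyl-1,3-diketone, by dehydration of its 2-hydroxyflavanone hemiketal (the flavone-forming event of the biosynthesis); prenyl is put on C-3 at the diketone stage.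
4. Diketone ⇐ Baker–Venkataraman rearrangement of the aryl ester from 2,6-dihydroxy-4-methoxyacetophenone and 2,4-bis(MOM-oxy)benzoic acid; iodine goes ortho to the one free OH, which is then capped so ring C can close only through the other oxygen.
5. Ring order: rings A and B are bought, ring C is closed in step 7, the oxepine ring in step 9.

Assumption: 1-(2,6-dihydroxy-4-methoxyphenyl)ethanone and (E)-3-methylbut-1-enylboronic acid pinacol ester are bought as catalogue chemicals.

The route is designed on paper and has not been run. The Shi face selectivity is assigned by analogy with the (R,R)-epoxides obtained from trans-disubstituted and trisubstituted alkenes.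

**Route**

Step 1
Reactants: 1 2,4-dihydroxybenzoic acid; 2 chloromethyl methyl ether (MOMCl); 3 lithium hydroxide
Product: 5 2,4-bis(methoxymethoxy)benzoic acid, via tris-MOM ester 4 (not isolated)
Conditions: MOMCl (4 equiv), iPr2NEt (5 equiv), CH2Cl2, 0 → 40 °C; then LiOH (3 equiv), THF/MeOH/H2O, rt; cold 0.5 M HCl to pH 4
Reagents that add atoms: chloromethyl methyl ether 2, COCCl; lithium hydroxide 3, [Li+].[OH-] (one carboxyl oxygen)
Why: MOM etherification of both phenols and the carboxylate under amine base, then saponification of the much more labile acyloxymethyl ester, gives the acid with both aryl MOM ethers intact (acetal protection, then ester hydrolysis).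

Step 2
Reactants: 5 2,4-bis(methoxymethoxy)benzoic acid; 6 1-(2,6-dihydroxy-4-methoxyphenyl)ethanone
Product: 7 2-acetyl-3-hydroxy-5-methoxyphenyl 2,4-bis(methoxymethoxy)benzoate
Conditions: DCC (1.1 equiv), DMAP (10 mol%), CH2Cl2/THF, 0 °C → rt; 6 in 1.3-fold excess
Reagents that add atoms: none
Why: Steglich esterification; ketone 6 has a mirror plane so either phenol gives the same mono-ester, and the remaining OH is held in a hydrogen bond to the ketone, which holds back a second acylation.

Step 3
Reactants: 7 2-acetyl-3-hydroxy-5-methoxyphenyl 2,4-bis(methoxymethoxy)benzoate; 8 N-iodosuccinimide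
Product: 9 2-acetyl-3-hydroxy-4-iodo-5-methoxyphenyl 2,4-bis(methoxymethoxy)benzoate
Conditions: NIS (1.05 equiv), DMF, 0 °C → rt, dark
Reagents that add atoms: N-iodosuccinimide 8, O=C1CCC(=O)N1I
Why: Electrophilic aromatic iodination goes ortho to the only free phenol, at the carbon between OH and OMe (as in the 3-iodination of 2-hydroxy-4,6-dimethoxyacetophenone), while the acyloxy-flanked position and the ester-deactivated ring B are slower under acid-free conditions.

Step 4
Reactants: 9 2-acetyl-3-hydroxy-4-iodo-5-methoxyphenyl 2,4-bis(methoxymethoxy)benzoate; 2 chloromethyl methyl ether (MOMCl)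
Product: 10 2-acetyl-4-iodo-5-methoxy-3-(methoxymethoxy)phenyl 2,4-bis(methoxymethoxy)benzoate
Conditions: MOMCl (3 equiv), iPr2NEt (4 equiv), Bu4NI (10 mol%), CH2Cl2, 40 °C
Reagents that add atoms: chloromethyl methyl ether 2, COCCl
Why: MOM etherification with a non-enolising amine base (no premature acyl transfer) caps the iodine-flanked oxygen, the future 5-OH, so that later only the oxygen now held as the ester can close ring C and iodine is fixed at C-6.

Step 5
Reactants: 10 2-acetyl-4-iodo-5-methoxy-3-(methoxymethoxy)phenyl 2,4-bis(methoxymethoxy)benzoate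
Product: 11 1-[2,4-bis(methoxymethoxy)phenyl]-3-[6-hydroxy-3-iodo-4-methoxy-2-(methoxymethoxy)phenyl]propane-1,3-dione
Conditions: LiN(SiMe3)2 (3 equiv), THF, −78 → 0 °C; AcOH quench
Reagents that add atoms: none
Why: Baker–Venkataraman rearrangement: the lithium enolate of the acetyl group attacks the neighbouring aryl ester and the tetrahedral intermediate collapses to the stabilised 1,3-diketonate, releasing the phenol that becomes O-1.

Step 6
Reactants: 11 1-[2,4-bis(methoxymethoxy)phenyl]-3-[6-hydroxy-3-iodo-4-methoxy-2-(methoxymethoxy)phenyl]propane-1,3-dione; 12 1-bromo-3-methylbut-2-ene (prenyl bromide)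
Product: 13 1-[2,4-bis(methoxymethoxy)phenyl]-3-[6-hydroxy-3-iodo-4-methoxy-2-(methoxymethoxy)phenyl]-2-(3-methylbut-2-enyl)propane-1,3-dione (racemic)
Conditions: prenyl bromide (1.2 equiv), K2CO3 (2 equiv), acetone, rt → 45 °C
Reagents that add atoms: 1-bromo-3-methylbut-2-ene 12, CC(C)=CCBr
Why: C-alkylation of the soft 1,3-diketonate by the allylic bromide (SN2, the laboratory counterpart of enzymatic prenyl transfer to C-3) outruns O-alkylation of the chelated phenol; the new stereocentre is racemic and is erased in step 7.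

Step 7
Reactants: 13 1-[2,4-bis(methoxymethoxy)phenyl]-3-[6-hydroxy-3-iodo-4-methoxy-2-(methoxymethoxy)phenyl]-2-(3-methylbut-2-enyl)propane-1,3-dione
Product: 16 2-(2,4-dihydroxyphenyl)-5-hydroxy-6-iodo-7-methoxy-3-(3-methylbut-2-enyl)-4H-chromen-4-one, via 2-hydroxyflavanone hemiketal 14 (not isolated), via tri-MOM flavone 15 (not isolated)
Conditions: HCl (2 M in MeOH), 0 °C, 30 min; then 50 °C, 3 h
Reagents that add atoms: none
Why: Acid-catalysed cyclodehydration: the only free phenol adds to the aryl ketone to give the 2-hydroxyflavanone hemiketal, whose loss of water (the flavone-forming event of the biosynthesis) is complete at 0 °C before warming solvolyses the three MOM acetals; no stereocentre remains.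

Step 8
Reactants: 16 2-(2,4-dihydroxyphenyl)-5-hydroxy-6-iodo-7-methoxy-3-(3-methylbut-2-enyl)-4H-chromen-4-one; 17 (E)-4,4,5,5-tetramethyl-2-(3-methylbut-1-enyl)-1,3,2-dioxaborolane
Product: 18 artocarpin, 2-(2,4-dihydroxyphenyl)-5-hydroxy-7-methoxy-6-[(E)-3-methylbut-1-enyl]-3-(3-methylbut-2-enyl)-4H-chromen-4-one
Conditions: Pd(OAc)2 (5 mol%), SPhos (10 mol%), K3PO4 (5 equiv), dioxane/H2O (5:1), 80 °C
Reagents that add atoms: (E)-4,4,5,5-tetramethyl-2-(3-methylbut-1-enyl)-1,3,2-dioxaborolane 17, CC(C)/C=C/B1OC(C)(C)C(C)(C)O1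
Why: Suzuki–Miyaura coupling of the aryl iodide with the (E)-alkenylboronate proceeds with retention of alkene geometry, tolerates free phenols and the prenyl group, and brings in the acid-sensitive electron-rich styrene only after the acid step.

Step 9
Reactants: 18 artocarpin; 19 potassium peroxymonosulfate
Product: 21 (S)-oxepinoflavone target CNP0216454.2, via (R)-epoxide 20 (not isolated)
Conditions: D-fructose-derived Shi ketone (30 mol%), KHSO5 (1.2 equiv, as 2KHSO5·KHSO4·K2SO4), K2CO3, Bu4NHSO4 (5 mol%), MeCN/CH2(OMe)2/aq. Na2B4O7 buffer (pH 10.5), 0 °C, 2 h; then 40 °C, 6 h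
Reagents that add atoms: potassium peroxymonosulfate 19, [K+].[O-]S(=O)(=O)OO
Why: Shi asymmetric epoxidation followed in the same flask by base-mediated 7-exo-tet epoxide opening: the dioxirane from the D-fructose-derived ketone epoxidises the more nucleophilic trisubstituted prenyl alkene (the twisted, di-ortho-flanked styrenyl alkene and the chromone alkene are slower) on the face that gives the (R)-epoxide, and the 2'-phenoxide then attacks its secondary carbon by SN2 with inversion, which closes the oxepine as in the presumed biosynthesis and sets the (S)-centre.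

**Compound list**
1 | 2,4-dihydroxybenzoic acid | OC(=O)c1ccc(O)cc1O | starting material
2 | chloromethyl methyl ether (MOMCl) | COCCl | starting material
3 | lithium hydroxide | [Li+].[OH-] | starting material
4 | methoxymethyl 2,4-bis(methoxymethoxy)benzoate (tris-MOM ester) | COCOC(=O)c1ccc(OCOC)cc1OCOC | intermediate
5 | 2,4-bis(methoxymethoxy)benzoic acid | OC(=O)c1ccc(OCOC)cc1OCOC | intermediate
6 | 1-(2,6-dihydroxy-4-methoxyphenyl)ethanone | CC(=O)c1c(O)cc(OC)cc1O | starting material
7 | 2-acetyl-3-hydroxy-5-methoxyphenyl 2,4-bis(methoxymethoxy)benzoate | CC(=O)c1c(O)cc(OC)cc1OC(=O)c1ccc(OCOC)cc1OCOC | intermediate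
8 | N-iodosuccinimide | O=C1CCC(=O)N1I | starting material
9 | 2-acetyl-3-hydroxy-4-iodo-5-methoxyphenyl 2,4-bis(methoxymethoxy)benzoate | CC(=O)c1c(O)c(I)c(OC)cc1OC(=O)c1ccc(OCOC)cc1OCOC | intermediate
10 | 2-acetyl-4-iodo-5-methoxy-3-(methoxymethoxy)phenyl 2,4-bis(methoxymethoxy)benzoate | CC(=O)c1c(OCOC)c(I)c(OC)cc1OC(=O)c1ccc(OCOC)cc1OCOC | intermediate
11 | 1-[2,4-bis(methoxymethoxy)phenyl]-3-[6-hydroxy-3-iodo-4-methoxy-2-(methoxymethoxy)phenyl]propane-1,3-dione | COCOc1ccc(C(=O)CC(=O)c2c(O)cc(OC)c(I)c2OCOC)c(OCOC)c1 | intermediate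
12 | 1-bromo-3-methylbut-2-ene (prenyl bromide) | CC(C)=CCBr | starting material
13 | 1-[2,4-bis(methoxymethoxy)phenyl]-3-[6-hydroxy-3-iodo-4-methoxy-2-(methoxymethoxy)phenyl]-2-(3-methylbut-2-enyl)propane-1,3-dione (racemic) | COCOc1ccc(C(=O)C(CC=C(C)C)C(=O)c2c(O)cc(OC)c(I)c2OCOC)c(OCOC)c1 | intermediate
14 | 2-[2,4-bis(methoxymethoxy)phenyl]-2-hydroxy-6-iodo-7-methoxy-5-(methoxymethoxy)-3-(3-methylbut-2-enyl)chroman-4-one (hemiketal, racemic mixture of diastereomers) | COCOc1ccc(C2(O)Oc3cc(OC)c(I)c(OCOC)c3C(=O)C2CC=C(C)C)c(OCOC)c1 | intermediate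
15 | 2-[2,4-bis(methoxymethoxy)phenyl]-6-iodo-7-methoxy-5-(methoxymethoxy)-3-(3-methylbut-2-enyl)-4H-chromen-4-one (tri-MOM flavone) | COCOc1ccc(-c2oc3cc(OC)c(I)c(OCOC)c3c(=O)c2CC=C(C)C)c(OCOC)c1 | intermediate
16 | 2-(2,4-dihydroxyphenyl)-5-hydroxy-6-iodo-7-methoxy-3-(3-methylbut-2-enyl)-4H-chromen-4-one | COc1cc2oc(-c3ccc(O)cc3O)c(CC=C(C)C)c(=O)c2c(O)c1I | intermediate
17 | (E)-4,4,5,5-tetramethyl-2-(3-methylbut-1-enyl)-1,3,2-dioxaborolane | CC(C)/C=C/B1OC(C)(C)C(C)(C)O1 | starting material
18 | artocarpin, 2-(2,4-dihydroxyphenyl)-5-hydroxy-7-methoxy-6-[(E)-3-methylbut-1-enyl]-3-(3-methylbut-2-enyl)-4H-chromen-4-one | COc1cc2oc(-c3ccc(O)cc3O)c(CC=C(C)C)c(=O)c2c(O)c1/C=C/C(C)C | intermediate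
19 | potassium peroxymonosulfate (KHSO5) | [K+].[O-]S(=O)(=O)OO | starting material
20 | 2-(2,4-dihydroxyphenyl)-3-{[(2R)-3,3-dimethyloxiran-2-yl]methyl}-5-hydroxy-7-methoxy-6-[(E)-3-methylbut-1-enyl]-4H-chromen-4-one | COc1cc2oc(-c3ccc(O)cc3O)c(C[C@H]3OC3(C)C)c(=O)c2c(O)c1/C=C/C(C)C | intermediate
21 | target CNP0216454.2: 5,4'-dihydroxy-7-methoxy-6-[(E)-3-methylbut-1-enyl]flavone whose C-3 and O-2' are bridged by CH2–CH[C(CH3)2OH] (oxepine ring, bridging CH of S configuration) | COc1cc2oc3c(c(=O)c2c(O)c1/C=C/C(C)C)C[C@@H](C(C)(C)O)Oc1cc(O)ccc1-3 | target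

**Step count**
Total steps: 9. Longest linear sequence: 9 (1 → 21); 8 counted from ketone 6.

**Steps most likely to fail**

Risk 1, step 9. The dioxirane may also attack the styrenyl alkene, the phenoxides may be oxidised at pH 10.5, and the 7-exo closure is slower than the familiar 5-exo case. The 2'- and 4'-phenoxides are vinylogous carboxylates, which should make them poor substrates for the dioxirane, and the oxidant is kept limiting. The fallback sets out from 18 and comes back at 21. All three phenols are acetylated (Ac2O, pyridine, DMAP, 50 °C) to give tri-O-acetylartocarpin F1, in which no phenoxide is present and the 5-O-acetyl group lowers the electron density of ring A and of its styrenyl alkene. Shi epoxidation under the step 9 conditions, kept at 0 °C, gives the isolated (R)-epoxide of tri-O-acetylartocarpin F2, whose ee can be measured before the ring is closed. K2CO3 in MeOH (rt → 40 °C) then removes the acetates, and the freed 2'-phenoxide opens the epoxide to 21.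

Risk 2, step 7. If the MOM group next to the ketone on ring A (or the 2'-MOM group on ring B) is lost before the hemiketal has dehydrated, ring C can close through the wrong oxygen, and the prenyl group may add HCl or MeOH on long heating. The fallback sets out from 13 and comes back at 18. The hemiketal is dehydrated without protic acid (SOCl2, pyridine, CH2Cl2, −20 °C) and flavone 15 is isolated with all three MOM groups in place. Suzuki coupling with 17 under the conditions of step 8 gives tri-O-MOM artocarpin F3. The MOM groups are then removed within minutes by ZnBr2 and n-PrSH in CH2Cl2 at 0 °C, which gives 18 without exposing the prenyl or styrenyl groups to hot acid.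

Risk 3, step 3. Iodination could go para to the free OH (next to the ester oxygen), onto ring B, or twice. The fallback sets out from 6 and comes back at 9. Ketone 6 is iodinated first (NIS, 1.0 equiv, DMF, −20 °C); because 6 is symmetric only one mono-iodide can form, 1-(2,6-dihydroxy-3-iodo-4-methoxyphenyl)ethanone F4. Steglich esterification with 5 then takes the less hindered OH, the one remote from iodine, and gives 9, so the regiochemistry rests on sterics in the acylation instead of on the site of iodination.

**Further compounds**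
F1 | step 9 | tri-O-acetylartocarpin | COc1cc2oc(-c3ccc(OC(C)=O)cc3OC(C)=O)c(CC=C(C)C)c(=O)c2c(OC(C)=O)c1/C=C/C(C)C
F2 | step 9 | (R)-epoxide of tri-O-acetylartocarpin | COc1cc2oc(-c3ccc(OC(C)=O)cc3OC(C)=O)c(C[C@H]3OC3(C)C)c(=O)c2c(OC(C)=O)c1/C=C/C(C)C
F3 | step 7 | tri-O-MOM artocarpin | COCOc1ccc(-c2oc3cc(OC)c(/C=C/C(C)C)c(OCOC)c3c(=O)c2CC=C(C)C)c(OCOC)c1
F4 | step 3 | 1-(2,6-dihydroxy-3-iodo-4-methoxyphenyl)ethanone | CC(=O)c1c(O)cc(OC)c(I)c1O
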